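The route rests on cutting the dihydropyran ring of the chroman at O1–C2 together with the bond from the exocyclic CH2 on C2 to C6 of the hexahydroindenone. C2 is a quaternary carbon that carries the ring oxygen, a methyl and a CH2 bound to the sp2 β-carbon of the enone: the retron of an alkene oxy-alkenylation. One palladium-catalysed carboetherification therefore joins phenol 5, which carries a 3-methylbut-3-enyl chain, to the enantiopure β-bromo enone 19, closes the pyran ring as the last ring and sets C2 under ligand control. The cis-3a,7a-dimethylhydrindane comes from an asymmetric conjugate methylation and an intramolecular enolate alkylation.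

Key step: step 12

Remark: 3-bromocyclohex-2-en-1-one and dibromotriphenylphosphorane are taken as purchasable; in the two ligand-controlled steps (4 and 12) the ligand antipode that delivers the drawn configuration is used, and the descriptors in the names are those the target requires.

Step 1
Reactants: 1 4-methoxy-2-methylphenol
Product: 2 2-[(dimethylamino)methyl]-4-methoxy-6-methylphenol
Conditions: aq. CH2O, aq. Me2NH, EtOH, 80 °C
Reagents that add atoms: formaldehyde, C=O; dimethylamine, CNC
Why: Mannich reaction, in which the iminium ion from formaldehyde and dimethylamine attacks the only free position ortho to the phenol OH, the stronger director.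

Step 2
Reactants: 2 2-[(dimethylamino)methyl]-4-methoxy-6-methylphenol
Product: 5 4-methoxy-2-methyl-6-(3-methylbut-3-en-1-yl)phenol, via ammonium iodide 3 (not isolated), via quinone methide 4 (not isolated)
Conditions: MeI, THF, 20 °C; then 2-methylallylmagnesium chloride (3 equiv), THF, –78 to 20 °C; aq. NH4Cl
Reagents that add atoms: 2-methylallylmagnesium chloride, CC(=C)C[Mg]Cl
Why: N-methylation makes the amine a leaving group, the first equivalent of Grignard reagent deprotonates the phenol so that trimethylamine is expelled to give the ortho-quinone methide, and a second equivalent adds 1,4 to its exocyclic CH2 with rearomatisation (ortho-quinone methide alkylation).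

Step 3
Reactants: 6 3-chloroprop-1-ene (allyl chloride); 7 3-bromocyclohex-2-en-1-one
Product: 9 3-(3-chloropropyl)cyclohex-2-en-1-one, via alkylborane 8 (not isolated)
Conditions: 9-BBN, THF, 0 to 20 °C; then 7, Pd(dppf)Cl2 (cat.), aq. K3PO4, DMF, 50 °C
Reagents that add atoms: none
Why: Anti-Markovnikov hydroboration of allyl chloride followed by B-alkyl Suzuki–Miyaura coupling with the vinylogous acyl bromide, in which the primary alkyl chloride is inert to palladium.

Step 4
Reactants: 9 3-(3-chloropropyl)cyclohex-2-en-1-one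
Product: 11 (3R)-3-(3-chloropropyl)-3-methylcyclohex-1-en-1-yl acetate, via aluminium enolate 10 (not isolated)
Conditions: Me3Al, copper thiophene-2-carboxylate Cu(O2CC4H3S) (cat.), chiral biphenol-based phosphoramidite ligand (cat.), Et2O, –30 °C; then Ac2O, –30 to 20 °C
Reagents that add atoms: trimethylaluminium, C[Al](C)C; acetic anhydride, CC(=O)OC(C)=O
Why: Copper-catalysed asymmetric conjugate addition of Me3Al to the β-substituted cyclohexenone should set the quaternary stereocenter (methyl delivered to the Si face of C3 under control of the chiral phosphoramidite–copper complex), and O-acetylation of the aluminium enolate stores the enolate regiochemistry.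

Step 5
Reactants: 11 (3R)-3-(3-chloropropyl)-3-methylcyclohex-1-en-1-yl acetate
Product: 13 (3R)-3-(3-chloropropyl)-2,3-dimethylcyclohexan-1-one (C2 epimers), via lithium enolate 12 (not isolated)
Conditions: MeLi (2.1 equiv), THF, 0 °C; then HMPA, MeI, –78 to –40 °C
Reagents that add atoms: iodomethane, CI
Why: Methyllithium cleaves the enol acetate to the regiodefined lithium enolate, which should be C-methylated at C2 at low temperature faster than it displaces the remote chloride; the C2 center forms as a mixture that is erased in step 6 (regiospecific enolate alkylation).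

Step 6
Reactants: 13 (3R)-3-(3-chloropropyl)-2,3-dimethylcyclohexan-1-one
Product: 14 (3aS,7aS)-3a,7a-dimethyloctahydro-4H-inden-4-one
Conditions: KOtBu, NaI (cat.), tBuOH–THF, 50 °C
Reagents that add atoms: none
Why: Under equilibrating conditions the C2 enolate should close the cyclopentane by 5-exo-tet intramolecular alkylation; the three-carbon tether can only reach the enolate face on its own side, so the ring fusion is cis and C3a is set by C7a with the two methyl groups cis.

Step 7
Reactants: 14 (3aS,7aS)-3a,7a-dimethyloctahydro-4H-inden-4-one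
Product: 15 (3aS,7aS)-3a,7a-dimethyl-1,2,3,3a,7,7a-hexahydro-4H-inden-4-one
Conditions: 2-iodoxybenzoic acid (IBX), DMSO–fluorobenzene, 70 °C
Reagents that add atoms: none
Why: IBX-mediated α,β-dehydrogenation of the ketone, regiospecific because C3a is quaternary and only C5–C6 can be desaturated.

Step 8
Reactants: 15 (3aS,7aS)-3a,7a-dimethyl-1,2,3,3a,7,7a-hexahydro-4H-inden-4-one
Product: 16 (3aS,7aS)-5,6-epoxy-3a,7a-dimethyloctahydro-4H-inden-4-one
Conditions: 30% aq. H2O2, NaOH (cat.), MeOH, 0 to 20 °C
Reagents that add atoms: hydrogen peroxide, OO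
Why: Weitz–Scheffer nucleophilic epoxidation (hydroperoxide adds to C6, ring closure on oxygen); either epoxide face is acceptable because C5 and C6 lose their configuration in step 9.

Step 9
Reactants: 16 (3aS,7aS)-5,6-epoxy-3a,7a-dimethyloctahydro-4H-inden-4-one
Product: 17 (3aS,7aS)-3a,7a-dimethylhexahydro-1H-indene-4,6(2H,5H)-dione
Conditions: Pd(PPh3)4 (cat.), 1,2-bis(diphenylphosphino)ethane (cat.), toluene, 110 °C
Reagents that add atoms: none
Why: Zerovalent-palladium-catalysed isomerisation of the α,β-epoxy ketone to the β-diketone through oxidative addition at the Cα–O bond, β-hydride elimination at C6 and tautomerisation.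

Step 10
Reactants: 17 (3aS,7aS)-3a,7a-dimethylhexahydro-1H-indene-4,6(2H,5H)-dione
Product: 18 (3aS,7aS)-3a,7a-dimethyl-5-(2-methylprop-2-en-1-yl)hexahydro-1H-indene-4,6(2H,5H)-dione
Conditions: 2-methylallyl acetate (1.05 equiv), Pd(PPh3)4 (cat.), K2CO3, THF, 50 °C; dilute HCl work-up
Reagents that add atoms: 2-methylallyl acetate, CC(=C)COC(C)=O
Why: Tsuji–Trost allylation, in which the soft enolate of the cyclic 1,3-dione attacks the π-(2-methylallyl)palladium complex at carbon (C5) in preference to oxygen.

Step 11
Reactants: 18 (3aS,7aS)-3a,7a-dimethyl-5-(2-methylprop-2-en-1-yl)hexahydro-1H-indene-4,6(2H,5H)-dione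
Product: 19 (3aS,7aS)-6-bromo-3a,7a-dimethyl-5-(2-methylprop-2-en-1-yl)-1,2,3,3a,7,7a-hexahydro-4H-inden-4-one
Conditions: Ph3PBr2, Et3N, CH2Cl2, 0 to 20 °C
Reagents that add atoms: dibromotriphenylphosphorane, BrP(Br)(c1ccccc1)(c1ccccc1)c1ccccc1
Why: Conversion of the 2-alkyl-1,3-dione into the vinylogous acyl bromide through an enol oxyphosphonium salt; activation and bromide attack should occur at C6, flanked by CH2, and not at C4, shielded by the quaternary C3a.

Step 12
Reactants: 5 4-methoxy-2-methyl-6-(3-methylbut-3-en-1-yl)phenol; 19 (3aS,7aS)-6-bromo-3a,7a-dimethyl-5-(2-methylprop-2-en-1-yl)-1,2,3,3a,7,7a-hexahydro-4H-inden-4-one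
Product: 20 (3aS,7aS)-6-{[(2S)-6-methoxy-2,8-dimethyl-3,4-dihydro-2H-chromen-2-yl]methyl}-3a,7a-dimethyl-5-(2-methylprop-2-en-1-yl)-1,2,3,3a,7,7a-hexahydro-4H-inden-4-one
Conditions: Pd2(dba)3 (cat.), TADDOL-derived chiral monophosphite ligand (cat.), NaOtBu, toluene, 95 °C
Reagents that add atoms: none
Why: Oxidative addition of alkenyl bromide 19 to zerovalent palladium and bromide/phenoxide exchange should give an alkenyl(aryloxo)palladium species; syn migratory insertion of the 1,1-disubstituted alkene of 5 into the Pd–O bond closes the pyran ring in a 6-exo-trig mode (O1–C2 bond), and C(sp3)–C(sp2) reductive elimination from the resulting neopentyl-type alkyl(alkenyl)palladium intermediate, which has no β-hydrogen, forms the CH2–C6 bond. The closest known reaction type is the palladium-catalysed alkene carboetherification of 2-(but-3-enyl)phenols with aryl and alkenyl bromides, which gives 2,2-disubstituted chromans. The only new stereocenter, C2, is created in the oxypalladation and is controlled by the chiral ligand on palladium, because the hydrindenone stereocenters are too remote to bias the alkene face; any 2R epimer, like material from the minor enantiomer of the hydrindane, is a diastereomer of 20 and is removed by chromatography. The step needs chemoselectivity for alkene insertion over direct O-alkenylation (addition–elimination at C6 or C–O reductive elimination) and over Heck-type paths; the tetrasubstituted, α-branched C5=C6 bromide and the 2,6-disubstituted phenoxide disfavour O-alkenylation, and the 2-methylallyl group on C5 cannot reach the palladium-bound carbon in a favourable ring size.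

Step 13
Reactants: 20 (3aS,7aS)-6-{[(2S)-6-methoxy-2,8-dimethyl-3,4-dihydro-2H-chromen-2-yl]methyl}-3a,7a-dimethyl-5-(2-methylprop-2-en-1-yl)-1,2,3,3a,7,7a-hexahydro-4H-inden-4-one
Product: 21 (3aS,7aS)-5-(2-hydroxy-2-methylpropyl)-6-{[(2S)-6-methoxy-2,8-dimethyl-3,4-dihydro-2H-chromen-2-yl]methyl}-3a,7a-dimethyl-1,2,3,3a,7,7a-hexahydro-4H-inden-4-one
Conditions: Co(acac)2 (cat.), PhSiH3, O2 (1 atm), THF–iPrOH, 20 °C
Reagents that add atoms: dioxygen, O=O
Why: Mukaiyama hydration, in which hydrogen-atom transfer from a cobalt hydride to the terminal CH2 of the 1,1-disubstituted alkene gives the tertiary radical that is trapped by O2 and reduced to the Markovnikov alcohol, while the hindered tetrasubstituted enone should react far more slowly.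

Compound list
1 | 4-methoxy-2-methylphenol | COc1ccc(O)c(C)c1 | starting material
2 | 2-[(dimethylamino)methyl]-4-methoxy-6-methylphenol | CN(C)Cc1cc(OC)cc(C)c1O | intermediate
3 | (2-hydroxy-5-methoxy-3-methylbenzyl)trimethylammonium iodide | C[N+](C)(C)Cc1cc(OC)cc(C)c1O.[I-] | intermediate
4 | 4-methoxy-2-methyl-6-methylidenecyclohexa-2,4-dien-1-one | C=C1C=C(OC)C=C(C)C1=O | intermediate
5 | 4-methoxy-2-methyl-6-(3-methylbut-3-en-1-yl)phenol | COc1cc(C)c(O)c(CCC(C)=C)c1 | intermediate
6 | 3-chloroprop-1-ene (allyl chloride) | C=CCCl | starting material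
7 | 3-bromocyclohex-2-en-1-one | O=C1C=C(Br)CCC1 | starting material
8 | 9-(3-chloropropyl)-9-borabicyclo[3.3.1]nonane | ClCCCB1C2CCCC1CCC2 | intermediate
9 | 3-(3-chloropropyl)cyclohex-2-en-1-one | O=C1C=C(CCCCl)CCC1 | intermediate
10 | dimethylaluminium (3R)-3-(3-chloropropyl)-3-methylcyclohex-1-en-1-olate | C[Al](C)OC1=C[C@@](C)(CCCCl)CCC1 | intermediate
11 | (3R)-3-(3-chloropropyl)-3-methylcyclohex-1-en-1-yl acetate | CC(=O)OC1=C[C@@](C)(CCCCl)CCC1 | intermediate
12 | lithium (3R)-3-(3-chloropropyl)-3-methylcyclohex-1-en-1-olate | [Li]OC1=C[C@@](C)(CCCCl)CCC1 | intermediate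
13 | (3R)-3-(3-chloropropyl)-2,3-dimethylcyclohexan-1-one, mixture of C2 epimers | CC1C(=O)CCC[C@]1(C)CCCCl | intermediate
14 | (3aS,7aS)-3a,7a-dimethyloctahydro-4H-inden-4-one, cis-fused | C1CC(=O)[C@@]2(C)CCC[C@@]2(C)C1 | intermediate
15 | (3aS,7aS)-3a,7a-dimethyl-1,2,3,3a,7,7a-hexahydro-4H-inden-4-one | C1=CC(=O)[C@@]2(C)CCC[C@@]2(C)C1 | intermediate
16 | (3aS,7aS)-5,6-epoxy-3a,7a-dimethyloctahydro-4H-inden-4-one, epoxide face not controlled | C12OC1C(=O)[C@@]3(C)CCC[C@@]3(C)C2 | intermediate
17 | (3aS,7aS)-3a,7a-dimethylhexahydro-1H-indene-4,6(2H,5H)-dione | O=C1CC(=O)[C@@]2(C)CCC[C@@]2(C)C1 | intermediate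
18 | (3aS,7aS)-3a,7a-dimethyl-5-(2-methylprop-2-en-1-yl)hexahydro-1H-indene-4,6(2H,5H)-dione, C5 epimers and enol forms | O=C1C(CC(C)=C)C(=O)[C@@]2(C)CCC[C@@]2(C)C1 | intermediate
19 | (3aS,7aS)-6-bromo-3a,7a-dimethyl-5-(2-methylprop-2-en-1-yl)-1,2,3,3a,7,7a-hexahydro-4H-inden-4-one | BrC1=C(CC(C)=C)C(=O)[C@@]2(C)CCC[C@@]2(C)C1 | intermediate
20 | (3aS,7aS)-6-{[(2S)-6-methoxy-2,8-dimethyl-3,4-dihydro-2H-chromen-2-yl]methyl}-3a,7a-dimethyl-5-(2-methylprop-2-en-1-yl)-1,2,3,3a,7,7a-hexahydro-4H-inden-4-one | COc1cc(C)c2c(c1)CC[C@@](C)(CC1=C(CC(C)=C)C(=O)[C@@]3(C)CCC[C@@]3(C)C1)O2 | intermediate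
21 | (3aS,7aS)-5-(2-hydroxy-2-methylpropyl)-6-{[(2S)-6-methoxy-2,8-dimethyl-3,4-dihydro-2H-chromen-2-yl]methyl}-3a,7a-dimethyl-1,2,3,3a,7,7a-hexahydro-4H-inden-4-one (CNP0224132.2) | COc1cc(C)c2c(c1)CC[C@@](C)(CC1=C(CC(C)(C)O)C(=O)[C@@]3(C)CCC[C@@]3(C)C1)O2 | target

Total steps: 13. Longest linear sequence: 11 steps (steps 3 to 13, from 6 and 7); the phenol branch (steps 1 and 2) joins at step 12.

Steps most likely to fail

1. Step 12. Direct O-alkenylation of the phenoxide at C6 of the vinylogous acyl bromide may outrun alkene insertion, and facial selectivity in the oxypalladation may be modest. The fallback changes the electrophile from a vinylogous acyl bromide to a plain alkenyl bromide by masking the carbonyl. From 19, Luche reduction (NaBH4, CeCl3·7H2O, MeOH, 0 °C) should give the allylic alcohol F1, and silylation (TBSOTf, 2,6-lutidine) the silyl ether F2. The same carboetherification with 5 (Pd2(dba)3, chiral phosphite or S-Phos, NaOtBu, toluene) should then close the pyran ring to the silylated chroman F3. Bu4NF should release the chroman allylic alcohol F4, and Dess–Martin oxidation returns to 20. A 2R epimer remains a diastereomer throughout and is removed by chromatography.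

2. Step 6. Enolisation may occur away from C2, and E2 loss of HCl or O-alkylation may compete with ring closure. The fallback generates the C2 enolate regiospecifically instead of by equilibration. From 13, Me3SiCl, NaI and Et3N in MeCN at 60 °C should give the thermodynamic, tetrasubstituted silyl enol ether with concurrent chloride-to-iodide exchange, the iodo silyl enol ether F5. MeLi in THF then unmasks the C2 lithium enolate, which closes onto the iodide on warming and returns to 14.

3. Step 9. The hindered epoxide may stall, or be deoxygenated back to 15 instead of undergoing hydride migration. The fallback brings oxygen to C6 by conjugate borylation and not through the epoxide. From 15, B2pin2 with CuCl, NaOtBu, bis[2-(diphenylphosphino)phenyl] ether and MeOH in THF should give the β-boryl ketone F6. Oxidation with NaBO3·4H2O should give the β-hydroxy ketone F7, and Dess–Martin oxidation returns to the dione 17.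

Further compounds
F1 | step 12 | (3aS,7aS)-6-bromo-3a,7a-dimethyl-5-(2-methylprop-2-en-1-yl)-2,3,3a,4,7,7a-hexahydro-1H-inden-4-ol, C4 epimers | BrC1=C(CC(C)=C)C(O)[C@@]2(C)CCC[C@@]2(C)C1
F2 | step 12 | tert-butyldimethylsilyl ether of F1 | BrC1=C(CC(C)=C)C(O[Si](C)(C)C(C)(C)C)[C@@]2(C)CCC[C@@]2(C)C1
F3 | step 12 | (2S)-chroman from 5 and F2, 4-silyloxy analogue of 20 | COc1cc(C)c2c(c1)CC[C@@](C)(CC1=C(CC(C)=C)C(O[Si](C)(C)C(C)(C)C)[C@@]3(C)CCC[C@@]3(C)C1)O2
F4 | step 12 | 4-hydroxy analogue of 20 (allylic alcohol, C4 epimers) | COc1cc(C)c2c(c1)CC[C@@](C)(CC1=C(CC(C)=C)C(O)[C@@]3(C)CCC[C@@]3(C)C1)O2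
F5 | step 6 | {[(3R)-3-(3-iodopropyl)-2,3-dimethylcyclohex-1-en-1-yl]oxy}trimethylsilane | C[Si](C)(C)OC1=C(C)[C@@](C)(CCCI)CCC1
F6 | step 9 | (3aS,7aS)-3a,7a-dimethyl-6-(4,4,5,5-tetramethyl-1,3,2-dioxaborolan-2-yl)octahydro-4H-inden-4-one | CC1(C)OB(OC1(C)C)C1CC(=O)[C@@]2(C)CCC[C@@]2(C)C1
F7 | step 9 | (3aS,7aS)-6-hydroxy-3a,7a-dimethyloctahydro-4H-inden-4-one | OC1CC(=O)[C@@]2(C)CCC[C@@]2(C)C1
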